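The constant to read from the earlier runs is the steady fall of monomer in chains: in Sunday's run the readings lose 0.0869 /h of the charge from 1.33 h to 4.00 h, while free monomer reads near 4.9%, a quasi-steady state.

| flask | free monomer | initiator | remark | time |
|---|---|---|---|---|
| Sunday's | 0.50 M | 3.5 mM | run made earlier |  |
| Friday's | 0.50 M | 5.5 mM | run made earlier |  |
| flask | 0.50 M | 2.5 mM |  | 6.0 h |

| run | time / h | monomer in chains / % | free monomer / % |
|---|---|---|---|
| Sunday's | 0.250 | 60.8 | 17.6 |
| Sunday's | 0.500 | 68.0 | 6.8 |
| Sunday's | 0.833 | 66.6 | 4.1 |
| Sunday's | 1.33 | 62.5 | 4.9 |
| Sunday's | 2.00 | 56.4 | 4.8 |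
| Sunday's | 4.00 | 39.3 | 4.9 |
| Friday's | 0.250 | 71.8 | 10.3 |
| Friday's | 0.667 | 72.8 | 5.2 |
| Friday's | 1.33 | 66.6 | 4.6 |
| Friday's | 2.00 | 60.7 | 5.6 |
| Friday's | 3.00 | 50.8 | 6.1 |
| Friday's | 4.00 | 41.4 | 5.2 |

(each reading ± 0.5 percentage points)

- average number of monomer units in a chain (chains begun, living or dead) at 6.0 h
- part of the free monomer that has reacted at 6.0 h

- the average divides the monomer in chains by the number of chains begun, living and dead together
- the earlier runs do not show the number of chains; that part of a forecast is a guess

Carried from Sunday's last reading to 6.0 h, that line gives the chain share, the part of the charged free monomer still in chains at the asked time: 21.9%. Friday's run, with 5.5 mM of initiator, gives 22.5% the same way; Sunday's share, from the run with less initiator, is taken for the flask. At the early end, one chain is guessed per initiator charged, so the chain length is the share times free monomer charged over initiator charged, 43.8 for the flask, and the reacted part, taken from the last free monomer reading of Sunday's run, is 95.1%.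

The forecast is lower on length: 40 (28 to 54) and 95.5% (94.5% to 96.4%), on the ground that “This fits free monomer leaking irreversibly to a side product”.

The flask gives 40.4 and 95.4%, as forecast.

    free monomer + initiator → living end + monomer in chains (k = 0.0310 /M/s)
    free monomer + living end → monomer in chains + living end, rate k2*[living end]*[free monomer] (k = 0.540 /M/s)
    monomer in chains + living end → free monomer + living end, rate k3*[living end] as long as [monomer in chains] is above zero (k = 0.0170 /s)
    free monomer → uncatalysed product (k = 4.80 × 10⁻⁴ /s)

The flask holds 20.2% in chains against the carried 21.9%, and its 75.2% of uncatalysed product is the larger part. Its living end stands at 0.00250 M, equal to the initiator charged, with initiator at 0%. A neighbouring flask with 0.0043 M of initiator, all else held, reckons to 25.5 by the same share, and it gives 25.9, with 22.2% in chains.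

All runs are calculated for an exercise; the scatter is artificial.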